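**Retrosynthetic overview**

1. Prostanoid numbering is used throughout (C1 ester carbon, ring carbons C8–C12, chlorine on C10, octenyl chain C13–C20). The last operations are orthoester-to-ester unveiling, O-desilylation and acetylation of the C12 tertiary alcohol.
2. The strategy rests on the C5=C6 (Z)-alkene, a cis-1,2-disubstituted ethylene lying between sp3 C4 and sp2 C7 of the exocyclic dienone. It is cut on both sides (C4–C5 and C6–C7) into a C1–C4 orthoester Grignard reagent, acetylene and a C7 (E)-bromomethylene enone, which are joined in one pot by syn-carbocupration and palladium-catalysed alkenyl–alkenyl coupling.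
3. The bromomethylene enone comes from C8 formylation and deoxybromination of a 10-chloro-12-silyloxy enone, itself made by α-chlorination and Lindlar reduction of an octynyl enone.
4. C12 is set by anti 1,2-propargylation of (R)-4-silyloxycyclopentenone, followed by alkyne alkylation and oxidation at C9 (1,3-carbonyl transposition).
5. No ring is formed: the single five-membered carbocycle is bought with the starting enone.

Key step: step 11

Remark: the formyl ketone 14 is drawn as its chelated (Z)-enol, although a mixture of enol forms is expected; this has no consequence because step 9 sets the C7=C8 geometry.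

**Route**

Step 1
Reactants: 1 (R)-4-(tert-butyldimethylsilyloxy)cyclopent-2-en-1-one; 2 propargyl bromide (3-bromoprop-1-yne)
Product: 4 (1S,4R)-4-(tert-butyldimethylsilyloxy)-1-(prop-2-yn-1-yl)cyclopent-2-en-1-ol, via allenylmagnesium bromide 3 (not isolated)
Conditions: 2, Mg, HgCl2 (cat.), Et2O, 0 °C; then 1, Et2O, −78 °C; aq. NH4Cl
Reagents that add atoms: none
Why: Allenylmagnesium bromide propargylates the ketone by SE2' 1,2-addition to give the homopropargylic tertiary alcohol, and the C9 silyloxy group shields its own face so that the C12–C13 bond should form trans to it, which sets C12 (the minor cis adduct is removed by chromatography because it would lead into the enantiomeric series).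

Step 2
Reactants: 4 (1S,4R)-4-(tert-butyldimethylsilyloxy)-1-(prop-2-yn-1-yl)cyclopent-2-en-1-ol; 5 1-iodopentane
Product: 7 (1S,4R)-4-(tert-butyldimethylsilyloxy)-1-(oct-2-yn-1-yl)cyclopent-2-en-1-ol, via dilithium alkoxide-acetylide 6 (not isolated)
Conditions: n-BuLi (2.2 equiv), THF, −78 → 0 °C; then 5, DMPU, 0 °C → rt; aq. NH4Cl
Reagents that add atoms: none
Why: Double deprotonation gives the alkoxide–acetylide dianion, whose acetylide carbon is alkylated by the primary iodide (SN2 acetylide alkylation) while the hindered tertiary alkoxide remains unalkylated.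

Step 3
Reactants: 7 (1S,4R)-4-(tert-butyldimethylsilyloxy)-1-(oct-2-yn-1-yl)cyclopent-2-en-1-ol
Product: 8 (1S,4R)-1-(oct-2-yn-1-yl)cyclopent-2-ene-1,4-diol
Conditions: TBAF, THF, 0 °C → rt
Reagents that add atoms: none
Why: Fluoride-mediated silyl ether cleavage frees the C9 alcohol without touching the tertiary allylic alcohol or the alkyne, and it would also remove any silyl group that had migrated to the tertiary oxygen in step 2.

Step 4
Reactants: 8 (1S,4R)-1-(oct-2-yn-1-yl)cyclopent-2-ene-1,4-diol
Product: 9 (S)-4-hydroxy-4-(oct-2-yn-1-yl)cyclopent-2-en-1-one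
Conditions: MnO2 (activated, excess), CH2Cl2, rt
Reagents that add atoms: none
Why: MnO2 oxidises only the secondary allylic alcohol (allylic oxidation), the tertiary alcohol being unable to oxidise, which completes the 1,3-carbonyl transposition and leaves C12 as the only stereocentre.

Step 5
Reactants: 9 (S)-4-hydroxy-4-(oct-2-yn-1-yl)cyclopent-2-en-1-one
Product: 10 (S)-4-(oct-2-yn-1-yl)-4-(triethylsilyloxy)cyclopent-2-en-1-one
Conditions: TESOTf (1.2 equiv), 2,6-lutidine, CH2Cl2, −78 → 0 °C
Reagents that add atoms: triethylsilyl trifluoromethanesulfonate, CC[Si](CC)(CC)OS(=O)(=O)C(F)(F)F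
Why: The silyl triflate with a hindered pyridine base silylates the tertiary alcohol at low temperature faster than it enolises the ketone, and the silyl ether protects the β-hydroxy ketone against retro-aldol opening (and hence racemisation) in the later base-mediated steps.

Step 6
Reactants: 10 (S)-4-(oct-2-yn-1-yl)-4-(triethylsilyloxy)cyclopent-2-en-1-one
Product: 11 (S)-2-chloro-4-(oct-2-yn-1-yl)-4-(triethylsilyloxy)cyclopent-2-en-1-one
Conditions: PhSeCl (2.5 equiv), pyridine (3 equiv), CH2Cl2, rt
Reagents that add atoms: phenylselenenyl chloride, Cl[Se]c1ccccc1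
Why: The PhSeCl–pyridine reagent (Ley α-chlorination of enones) engages the enone by conjugate addition, α-selenenylation and elimination and then exchanges the α-selenium for chlorine with loss of PhSeSePh, which places chlorine on C10, the only enone α-position bearing hydrogen, under nearly neutral conditions that the silyl ether tolerates.

Step 7
Reactants: 11 (S)-2-chloro-4-(oct-2-yn-1-yl)-4-(triethylsilyloxy)cyclopent-2-en-1-one
Product: 12 (S)-2-chloro-4-[(Z)-oct-2-en-1-yl]-4-(triethylsilyloxy)cyclopent-2-en-1-one
Conditions: H2 (1 atm), Pd/CaCO3 poisoned with Pb(OAc)2 (Lindlar catalyst), quinoline, EtOAc, rt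
Reagents that add atoms: none
Why: Lindlar semihydrogenation delivers H2 syn to the alkyne on the poisoned palladium surface to give the 14Z alkene, while the hindered chloro-enone alkene and the vinylic C–Cl bond should not be reduced on the deactivated catalyst.

Step 8
Reactants: 12 (S)-2-chloro-4-[(Z)-oct-2-en-1-yl]-4-(triethylsilyloxy)cyclopent-2-en-1-one
Product: 14 (4R,5Z)-2-chloro-5-(hydroxymethylene)-4-[(Z)-oct-2-en-1-yl]-4-(triethylsilyloxy)cyclopent-2-en-1-one, via lithium dienolate 13 (not isolated)
Conditions: LiN(iPr)2 (1.2 equiv), THF, −78 °C; then CF3CH2OCHO, −78 °C; aq. NH4Cl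
Reagents that add atoms: 2,2,2-trifluoroethyl formate, O=COCC(F)(F)F
Why: Deprotonation can occur only at C8 (C10 bears chlorine and C12 is quaternary), and the cross-conjugated lithium enolate is C-formylated by the activated formate in a crossed Claisen condensation, β-elimination of the C12 silyloxide being disfavoured because it would give a cyclopentadienone.

Step 9
Reactants: 14 (4R,5Z)-2-chloro-5-(hydroxymethylene)-4-[(Z)-oct-2-en-1-yl]-4-(triethylsilyloxy)cyclopent-2-en-1-one
Product: 15 (4R,5E)-5-(bromomethylene)-2-chloro-4-[(Z)-oct-2-en-1-yl]-4-(triethylsilyloxy)cyclopent-2-en-1-one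
Conditions: Ph3PBr2, Et3N, CH2Cl2, 0 °C → rt
Reagents that add atoms: dibromotriphenylphosphorane, BrP(Br)(c1ccccc1)(c1ccccc1)c1ccccc1
Why: The enol oxygen of the vinylogous acid is activated as an oxyphosphonium salt and displaced by bromide through addition–elimination at C7 with loss of Ph3PO (deoxybromination of a β-dicarbonyl enol), and reversible bromide addition should settle the geometry on the E isomer, in which bromine points away from the C9 carbonyl oxygen.

Step 10
Reactants: 16 trimethyl 4-bromoorthobutyrate (4-bromo-1,1,1-trimethoxybutane)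
Product: 17 4,4,4-trimethoxybutylmagnesium bromide (used as a titrated Et2O solution)
Conditions: Mg turnings, I2 (cat.), Et2O, rt
Reagents that add atoms: magnesium, [Mg]
Why: Magnesium inserts into the primary C–Br bond (Grignard formation), and the orthoester, which has no electrophilic carbonyl and ionises only under acid, is inert to the reagent at or below room temperature.

Step 11
Reactants: 17 4,4,4-trimethoxybutylmagnesium bromide; 18 acetylene; 15 (4R,5E)-5-(bromomethylene)-2-chloro-4-[(Z)-oct-2-en-1-yl]-4-(triethylsilyloxy)cyclopent-2-en-1-one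
Product: 21 (4R,5E)-2-chloro-4-[(Z)-oct-2-en-1-yl]-4-(triethylsilyloxy)-5-[(Z)-7,7,7-trimethoxyhept-2-en-1-ylidene]cyclopent-2-en-1-one, via alkylcopper 19 (not isolated), via (Z)-alkenylcopper 20 (not isolated)
Conditions: 17 (2.2 equiv), CuBr·SMe2 (2.2 equiv), Et2O/Me2S, −45 °C; 18 (2.2 equiv), −45 → −20 °C, then N2 purge; 15 (1.0 equiv), Pd(PPh3)4 (5 mol %), THF, −20 → 0 °C, dark; aq. NH4Cl/NH3 (pH 8)
Reagents that add atoms: none
Why: The Grignard reagent transmetalates to the monovalent alkylcopper 19, which adds across acetylene through a four-centre syn transition state, so that C4 and copper are cis on C5=C6 in 20 and the 5Z geometry is fixed by mechanism as the C4–C5 bond forms. Zerovalent palladium then inserts with retention into the C7–Br bond of the vinylogous acyl bromide 15, the alkenyl group passes from copper to palladium, and reductive elimination forms C6–C7 with both alkene geometries retained (5Z,7E). The closest known reaction type is the carbocupration of acetylene followed by Pd(PPh3)4-catalysed coupling of the resulting (Z)-alkenylcopper with an alkenyl halide. No ring is closed and no stereocentre is created, C12 being untouched. The step needs C7–Br to react in preference to C10–Cl, which the weaker C–Br bond at the activated β-position of the enone secures, and it needs a single acetylene insertion, which low temperature and removal of excess acetylene before the coupling secure. The soft organocopper should not add to the C9 carbonyl, conjugate attack at C11 is blocked by the quaternary C12, and the orthoester is inert to the carbanionic reagents (no Lewis-acidic zinc salt is added for that reason).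

Step 12
Reactants: 21 (4R,5E)-2-chloro-4-[(Z)-oct-2-en-1-yl]-4-(triethylsilyloxy)-5-[(Z)-7,7,7-trimethoxyhept-2-en-1-ylidene]cyclopent-2-en-1-one
Product: 22 methyl (5Z,7E,12R,14Z)-10-chloro-9-oxo-12-(triethylsilyloxy)prosta-5,7,10,14-tetraen-1-oate
Conditions: PPTS (cat.), THF/H2O, 0 °C
Reagents that add atoms: water, O
Why: Orthoester hydrolysis under very mild acid proceeds through a dialkoxycarbenium ion and a hemiorthoester to the methyl ester, under conditions that the tertiary triethylsilyl ether and the dienone should survive.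

Step 13
Reactants: 22 methyl (5Z,7E,12R,14Z)-10-chloro-9-oxo-12-(triethylsilyloxy)prosta-5,7,10,14-tetraen-1-oate
Product: 23 methyl (5Z,7E,12R,14Z)-10-chloro-12-hydroxy-9-oxoprosta-5,7,10,14-tetraen-1-oate
Conditions: HF·pyridine, pyridine, THF, 0 °C → rt
Reagents that add atoms: none
Why: Buffered HF cleaves the tertiary silyl ether through Si–F bond formation (fluoride desilylation) without basic fluoride that would attack the electrophilic dienone, and C12 is not ionised because the adjacent electron-poor ring disfavours a cation there.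

Step 14
Reactants: 23 methyl (5Z,7E,12R,14Z)-10-chloro-12-hydroxy-9-oxoprosta-5,7,10,14-tetraen-1-oate
Product: 24 methyl (5Z,7E,12R,14Z)-12-acetoxy-10-chloro-9-oxoprosta-5,7,10,14-tetraen-1-oate
Conditions: Ac2O, DMAP, Et3N, CH2Cl2, rt, dark
Reagents that add atoms: acetic anhydride, CC(=O)OC(C)=O
Why: DMAP-catalysed acylation through the N-acetylpyridinium ion esterifies the hindered tertiary alcohol with retention at C12, since the C–O bond is not broken.

**Compound list**

1 | (R)-4-(tert-butyldimethylsilyloxy)cyclopent-2-en-1-one | O=C1C[C@@H](O[Si](C)(C)C(C)(C)C)C=C1 | starting material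
2 | propargyl bromide (3-bromoprop-1-yne) | C#CCBr | starting material
3 | allenylmagnesium bromide | C=C=C[Mg]Br | intermediate
4 | (1S,4R)-4-(tert-butyldimethylsilyloxy)-1-(prop-2-yn-1-yl)cyclopent-2-en-1-ol | C#CC[C@@]1(O)C=C[C@H](O[Si](C)(C)C(C)(C)C)C1 | intermediate
5 | 1-iodopentane | CCCCCI | starting material
6 | dilithium alkoxide-acetylide of 4 | [Li]C#CC[C@@]1(O[Li])C=C[C@H](O[Si](C)(C)C(C)(C)C)C1 | intermediate
7 | (1S,4R)-4-(tert-butyldimethylsilyloxy)-1-(oct-2-yn-1-yl)cyclopent-2-en-1-ol | CCCCCC#CC[C@@]1(O)C=C[C@H](O[Si](C)(C)C(C)(C)C)C1 | intermediate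
8 | (1S,4R)-1-(oct-2-yn-1-yl)cyclopent-2-ene-1,4-diol | CCCCCC#CC[C@@]1(O)C=C[C@H](O)C1 | intermediate
9 | (S)-4-hydroxy-4-(oct-2-yn-1-yl)cyclopent-2-en-1-one | CCCCCC#CC[C@@]1(O)C=CC(=O)C1 | intermediate
10 | (S)-4-(oct-2-yn-1-yl)-4-(triethylsilyloxy)cyclopent-2-en-1-one | CCCCCC#CC[C@@]1(O[Si](CC)(CC)CC)C=CC(=O)C1 | intermediate
11 | (S)-2-chloro-4-(oct-2-yn-1-yl)-4-(triethylsilyloxy)cyclopent-2-en-1-one | CCCCCC#CC[C@@]1(O[Si](CC)(CC)CC)C=C(Cl)C(=O)C1 | intermediate
12 | (S)-2-chloro-4-[(Z)-oct-2-en-1-yl]-4-(triethylsilyloxy)cyclopent-2-en-1-one | CCCCC/C=C\C[C@@]1(O[Si](CC)(CC)CC)C=C(Cl)C(=O)C1 | intermediate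
13 | lithium cross-conjugated dienolate of 12 (C8 deprotonated) | CCCCC/C=C\C[C@@]1(O[Si](CC)(CC)CC)C=C(Cl)C(O[Li])=C1 | intermediate
14 | (4R,5Z)-2-chloro-5-(hydroxymethylene)-4-[(Z)-oct-2-en-1-yl]-4-(triethylsilyloxy)cyclopent-2-en-1-one | CCCCC/C=C\C[C@@]1(O[Si](CC)(CC)CC)C=C(Cl)C(=O)/C1=C\O | intermediate
15 | (4R,5E)-5-(bromomethylene)-2-chloro-4-[(Z)-oct-2-en-1-yl]-4-(triethylsilyloxy)cyclopent-2-en-1-one | CCCCC/C=C\C[C@@]1(O[Si](CC)(CC)CC)C=C(Cl)C(=O)/C1=C/Br | intermediate
16 | trimethyl 4-bromoorthobutyrate (4-bromo-1,1,1-trimethoxybutane) | COC(CCCBr)(OC)OC | starting material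
17 | 4,4,4-trimethoxybutylmagnesium bromide | COC(OC)(OC)CCC[Mg]Br | intermediate
18 | acetylene | C#C | starting material
19 | (4,4,4-trimethoxybutyl)copper (as its MgBr2·SMe2 complex) | COC(OC)(OC)CCC[Cu] | intermediate
20 | [(Z)-6,6,6-trimethoxyhex-1-en-1-yl]copper | COC(OC)(OC)CCC/C=C\[Cu] | intermediate
21 | (4R,5E)-2-chloro-4-[(Z)-oct-2-en-1-yl]-4-(triethylsilyloxy)-5-[(Z)-7,7,7-trimethoxyhept-2-en-1-ylidene]cyclopent-2-en-1-one | CCCCC/C=C\C[C@@]1(O[Si](CC)(CC)CC)C=C(Cl)C(=O)/C1=C/C=C\CCCC(OC)(OC)OC | intermediate
22 | methyl (5Z,7E,12R,14Z)-10-chloro-9-oxo-12-(triethylsilyloxy)prosta-5,7,10,14-tetraen-1-oate | CCCCC/C=C\C[C@@]1(O[Si](CC)(CC)CC)C=C(Cl)C(=O)/C1=C/C=C\CCCC(=O)OC | intermediate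
23 | methyl (5Z,7E,12R,14Z)-10-chloro-12-hydroxy-9-oxoprosta-5,7,10,14-tetraen-1-oate | CCCCC/C=C\C[C@@]1(O)C=C(Cl)C(=O)/C1=C/C=C\CCCC(=O)OC | intermediate
24 | methyl (5Z,7E,12R,14Z)-12-acetoxy-10-chloro-9-oxoprosta-5,7,10,14-tetraen-1-oate | CCCCC/C=C\C[C@@]1(OC(C)=O)C=C(Cl)C(=O)/C1=C/C=C\CCCC(=O)OC | target

**Step count and risks**

Total step count: 14. Longest linear sequence: 13 steps (steps 1–9 and 11–14; step 10 is a one-step side branch).

Steps most likely to fail:

Step 11. The carbocupration may stall or run on to a second acetylene insertion, the alkylcopper may transfer its alkyl group instead of the alkenyl group, and copper-to-palladium transfer may be slow enough for homocoupling or loss of the C5 geometry to intervene; magnesium salts may also ionise the orthoester. The fallback prepares the (Z)-alkenyl donor separately and couples it under neutral conditions. Commercial methyl hex-5-ynoate would be C-stannylated with Bu3SnNEt2 to methyl 6-(tributylstannyl)hex-5-ynoate F1. Hydrozirconation of F1 with Cp2Zr(H)Cl followed by protonolysis should give methyl (Z)-6-(tributylstannyl)hex-5-enoate F2. Stille coupling of F2 with 15 (Pd2(dba)3, AsPh3, CuI, DMF, rt) would set out from 15 and come back to the route at 22, the methyl ester being already in place.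

Step 9. Reversible bromide addition–elimination may leave a mixture of C7=C8 geometries, HBr may strip the silyl ether, and the amine may add to the highly electrophilic product. The fallback sets out from 14 and replaces the halide by a sulfonate made under bromide-free, non-acidic conditions: TsCl, Et3N and catalytic DMAP in CH2Cl2 at 0 °C should give (4R,5E)-2-chloro-4-[(Z)-oct-2-en-1-yl]-5-(tosyloxymethylene)-4-(triethylsilyloxy)cyclopent-2-en-1-one F3. F3 would then be treated with the alkenylcopper 20 and Pd(PPh3)4 as in step 11, the sulfonate being displaced by addition–elimination or by insertion of zerovalent palladium, so that the route is rejoined at 21.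

Step 6. The selenenyl chloride may add across the side-chain alkyne, and conjugate attack at the hindered C11 next to the quaternary C12 may be slow. The fallback sets out from 10 and uses an enone-specific nucleophilic sequence. Epoxidation with t-BuOOH and DBU in CH2Cl2 should give (1R,4S,5S)-4-(oct-2-yn-1-yl)-4-(triethylsilyloxy)-6-oxabicyclo[3.1.0]hexan-2-one F4 (epoxide drawn anti to the silyloxy group; either epimer converges). Opening with LiCl and AcOH in THF at the activated α-carbon should give (2S,3R,4S)-2-chloro-3-hydroxy-4-(oct-2-yn-1-yl)-4-(triethylsilyloxy)cyclopentan-1-one F5. Mesylation and E1cB elimination (MsCl, Et3N, CH2Cl2, 0 °C) would come back to the route at 11.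

**Further compounds**

F1 | step 11 | methyl 6-(tributylstannyl)hex-5-ynoate | CCCC[Sn](CCCC)(CCCC)C#CCCCC(=O)OC
F2 | step 11 | methyl (Z)-6-(tributylstannyl)hex-5-enoate | CCCC[Sn](CCCC)(CCCC)/C=C\CCCC(=O)OC
F3 | step 9 | (4R,5E)-2-chloro-4-[(Z)-oct-2-en-1-yl]-5-(tosyloxymethylene)-4-(triethylsilyloxy)cyclopent-2-en-1-one | CCCCC/C=C\C[C@@]1(O[Si](CC)(CC)CC)C=C(Cl)C(=O)/C1=C/OS(=O)(=O)c2ccc(C)cc2
F4 | step 6 | (1R,4S,5S)-4-(oct-2-yn-1-yl)-4-(triethylsilyloxy)-6-oxabicyclo[3.1.0]hexan-2-one | CCCCCC#CC[C@@]1(O[Si](CC)(CC)CC)[C@H]2O[C@H]2C(=O)C1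
F5 | step 6 | (2S,3R,4S)-2-chloro-3-hydroxy-4-(oct-2-yn-1-yl)-4-(triethylsilyloxy)cyclopentan-1-one | CCCCCC#CC[C@@]1(O[Si](CC)(CC)CC)[C@@H](O)[C@H](Cl)C(=O)C1
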